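**Assumptions (one line each)**
- The target SMILES has no stereocenters. Ring flipping of the cyclophane is assumed fast, so no stereochemistry needs to be set.
- (3-Methoxybenzyl)triphenylphosphonium chloride is treated as a catalogue reagent.

**Retrosynthetic overview**
1. The 18-membered macrocycle is closed last at the quinone C–O bond. A ring-C phenoxide adds to C3 of a 2-(arylethyl)-1,4-benzoquinone (intramolecular oxa-Michael), and the resulting hydroquinone is reoxidised to the quinone.
2. The 2-alkylquinone comes from desymmetrising p-benzoquinone by decarboxylative radical alkylation with a 3-arylpropanoic acid.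
3. That acid is built from isovanillin and 4-fluorobenzaldehyde. The A–O–B diaryl ether is made by SNAr, the B–C bibenzyl by Wittig then hydrogenation, and the A–CH2CH2CO2H chain by Knoevenagel–Doebner then hydrogenation.
4. Ring-formation order: all three benzenoid rings are preinstalled, then diaryl ether A–O–B, then the bibenzyls, then the substituted quinone, and finally the macrocycle.

**Route**

**Step 1**
- Reactants: 1 isovanillin (3-hydroxy-4-methoxybenzaldehyde); 2 (3-methoxybenzyl)triphenylphosphonium chloride.
- Product: 3 (E/Z)-2-methoxy-5-[2-(3-methoxyphenyl)ethenyl]phenol.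
- Conditions: t-BuOK (2.2 equiv), THF, 0 °C → rt.
- Reagents that add atoms: none.
- Why: Wittig olefination. The first equivalent of base deprotonates the free phenol and the second makes the ylide. The alkene geometry is irrelevant because it is hydrogenated later, and no stereocenter is formed.

**Step 2**
- Reactants: 3; 4 4-fluorobenzaldehyde.
- Product: 5 4-[2-methoxy-5-(2-(3-methoxyphenyl)ethenyl)phenoxy]benzaldehyde.
- Conditions: K2CO3, DMF, 120 °C.
- Reagents that add atoms: none.
- Why: SNAr of the phenoxide on the aldehyde-activated aryl fluoride forms the ring A–O–ring B ether with the correct meta relationship to the chain on ring B. The ortho OMe becomes the free OH after step 5.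

**Step 3**
- Reactants: 5; 6 malonic acid.
- Product: 7 (E)-3-{4-[2-methoxy-5-(2-(3-methoxyphenyl)ethenyl)phenoxy]phenyl}propenoic acid.
- Conditions: pyridine, piperidine (cat.), 100 °C.
- Reagents that add atoms: none (malonic acid is the reactant).
- Why: Knoevenagel–Doebner condensation with decarboxylation gives the cinnamic acid directly. The stilbene alkene is untouched, and the new alkene is E and is reduced next.

**Step 4**
- Reactants: 7.
- Product: 8 3-{4-[2-methoxy-5-(2-(3-methoxyphenyl)ethyl)phenoxy]phenyl}propanoic acid.
- Conditions: H2 (1 atm), 10% Pd/C, EtOAc/MeOH, rt.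
- Reagents that add atoms: none.
- Why: Catalytic hydrogenation reduces both C=C bonds to give the bibenzyl and the arylpropanoic acid. The aryl methyl ethers and diaryl ether are stable, and no stereocenters result.

**Step 5**
- Reactants: 8.
- Product: 9 3-{4-[2-hydroxy-5-(2-(3-hydroxyphenyl)ethyl)phenoxy]phenyl}propanoic acid.
- Conditions: BBr3 (4 equiv), CH2Cl2, −78 → 0 °C; aqueous workup.
- Reagents that add atoms: none.
- Why: BBr3 demethylation of both aryl methyl ethers at low temperature leaves the diaryl ether and the acid intact. This step comes before the quinone is formed, since a quinone would not survive BBr3.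

**Step 6**
- Reactants: 9; 10 p-benzoquinone (4 equiv).
- Product: 11 2-[2-(4-{2-hydroxy-5-[2-(3-hydroxyphenyl)ethyl]phenoxy}phenyl)ethyl]-1,4-benzoquinone.
- Conditions: AgNO3 (0.2 equiv), (NH4)2S2O8 (1.5 equiv), MeCN/H2O 1:1, 70 °C.
- Reagents that add atoms: none.
- Why: Kochi–Anderson decarboxylative radical alkylation. Ag(II) oxidises the acid and CO2 is lost to give the 2-arylethyl radical, which adds to p-benzoquinone and breaks its symmetry. Excess benzoquinone prevents dialkylation, and the acidic medium keeps the phenols protonated so they cannot add prematurely.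

**Step 7**
- Reactants: 11.
- Product: 12 Marchantinquinone.
- Conditions: Cs2CO3 (1.5 equiv), DMF (2 mM, syringe-pump addition over 10 h), rt, air; then Ag2O (3 equiv), CH2Cl2, rt; NH4Cl quench.
- Reagents that add atoms: none.
- Why: Proposed new method: the ring-C phenoxide adds intramolecularly to C3 of the tethered 2-alkylquinone. This forms the 18-membered ring, and the resulting aryloxyhydroquinone is oxidised back to the quinone by air and Ag2O. The mechanistic basis is the oxa-Michael addition of phenoxides to electron-poor quinones followed by oxidative rearomatisation and reoxidation, closest to oxa-Michael/Thiele-type additions to quinones. The tether and high dilution are meant to favour C3 over the electronically preferred C5/C6. The ring-B phenoxide cannot reach the quinone without forming a strained [8]paracyclophane-type ring. The oxidation only restores the quinone, and no stereocenter is formed.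

**Compound list**

| No. | Name | SMILES | Role |
|---|---|---|---|
| 1 | isovanillin | COc1ccc(C=O)cc1O | starting material |
| 2 | (3-methoxybenzyl)triphenylphosphonium chloride | COc1cccc(c1)C[P+](c1ccccc1)(c1ccccc1)c1ccccc1.[Cl-] | starting material |
| 3 | 2-methoxy-5-[2-(3-methoxyphenyl)ethenyl]phenol (E/Z) | COc1ccc(C=Cc2cccc(OC)c2)cc1O | intermediate |
| 4 | 4-fluorobenzaldehyde | O=Cc1ccc(F)cc1 | starting material |
| 5 | 4-[2-methoxy-5-(2-(3-methoxyphenyl)ethenyl)phenoxy]benzaldehyde | COc1ccc(C=Cc2cccc(OC)c2)cc1Oc1ccc(C=O)cc1 | intermediate |
| 6 | malonic acid | OC(=O)CC(=O)O | starting material |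
| 7 | (E)-3-{4-[2-methoxy-5-(2-(3-methoxyphenyl)ethenyl)phenoxy]phenyl}propenoic acid | COc1ccc(C=Cc2cccc(OC)c2)cc1Oc1ccc(/C=C/C(=O)O)cc1 | intermediate |
| 8 | 3-{4-[2-methoxy-5-(2-(3-methoxyphenyl)ethyl)phenoxy]phenyl}propanoic acid | COc1ccc(CCc2cccc(OC)c2)cc1Oc1ccc(CCC(=O)O)cc1 | intermediate |
| 9 | 3-{4-[2-hydroxy-5-(2-(3-hydroxyphenyl)ethyl)phenoxy]phenyl}propanoic acid | Oc1ccc(CCc2cccc(O)c2)cc1Oc1ccc(CCC(=O)O)cc1 | intermediate |
| 10 | p-benzoquinone | O=C1C=CC(=O)C=C1 | starting material |
| 11 | 2-alkyl-1,4-benzoquinone (seco-macrocycle) | O=C1C=CC(=O)C(CCc2ccc(Oc3cc(CCc4cccc(O)c4)ccc3O)cc2)=C1 | intermediate |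
| 12 | Marchantinquinone | O=C1C=CC(=O)C2=C1CCc1ccc(cc1)Oc1cc(ccc1O)CCc1cccc(c1)O2 | target |

**Total step count:** 7.

**Longest linear sequence:** 7 (1 → 3 → 5 → 7 → 8 → 9 → 11 → 12).

**Three steps most likely to fail**
1. **Step 7 (macrocyclic oxa-Michael).** It may give C5/C6 attack, C-attack by the phenoxide, or oligomers.
   - Fallback: close the ring by intramolecular Ullmann C–O coupling (CuI/N,N-dimethylglycine, Cs2CO3) of ring-C phenol onto a 2-bromo-3-alkyl-1,4-dimethoxybenzene precursor, then oxidise with CAN. This is a different ring-closing strategy.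
2. **Step 6 (radical alkylation of a polyphenolic acid).** Persulfate may oxidise the free phenols.
   - Fallback: build the alkylquinone by Sonogashira coupling of 2-iodo-1,4-dimethoxybenzene with the alkyne derived from aldehyde 5 (Ohira–Bestmann), hydrogenation, and CAN oxidation, with the phenols carried as benzyl ethers.
3. **Step 5 (double BBr3 demethylation).** It may cleave the diaryl ether or cause decomposition.
   - Fallback: start from 4-benzyloxy-3-hydroxybenzaldehyde and (3-benzyloxybenzyl)triphenylphosphonium salt. Both phenols are then unmasked by hydrogenolysis in step 4, and step 5 is removed.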